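Write the balance of D in fractions of its charge: if G stands at a steady level, D feeds J at a steady fraction per minute, and J at any time is that fraction times the area under the curve of D against time.

| setting | Saturday's | alpha | zeta |
|---|---|---|---|
| D | 86 mM | 43 mM | 43 mM |
| E | 2.4 mM (held) | 2.4 mM (held) | 2.4 mM (held) |
| temperature | 100 °C | 100 °C | 115 °C |
| remark | run made earlier |  |  |
| time |  | 3.0 h | 3.0 h |

Saturday's run (percent of the D charged)

| time / min | J / % |
|---|---|
| 3.00 | 0.7 |
| 10.0 | 2.0 |
| 15.0 | 2.9 |
| 25.0 | 4.0 |
| 40.0 | 6.0 |

(readings scatter by 0.3 percentage points)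

- percent here means D units held: one X counts as two
- at the start none of G is dissolved
- steps under discussion: D + G -> J; D -> Z; E <-> G; 2 D -> X
- the earlier runs do not show what temperature does; that part of a forecast is a guess

1. which of the two there is more of at the end, alpha (J / Z)
2. which of the two there is more of at the end, zeta (J / Z)
3. amount of J at the end, in percent of the D charged, alpha
4. amount of J at the end, in percent of the D charged, zeta

Saturday's run shows J at 0.7% after 3.00 min and 2.0% after 10.0 min, with no visible lag. So we take G at its held level and the J step as pseudo-first-order in D. The early readings give 0.00200 min⁻¹, and this fraction of the D present turned to J each minute is our J clock. Being a fraction, it carries over to alpha's charge.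

For the ceiling, suppose J were the sole drain on D. Then alpha reaches 30.2% in 3.0 h. For the floor, Saturday's 6.0% at 40.0 min implies a mean D of 75.0%, a reading with its scatter, so D fell at about 0.0125 min⁻¹. Taking that whole fall as first order is the pessimistic reading, since a dimerising loss would ease at alpha's half charge. It gives 14.3%.

The forecast puts alpha at 20% (12% to 31%), above our floor and below our ceiling. For zeta it says 21% (10% to 42%), “assuming everything speeds up about threefold”, and it names Z for alpha and Z for zeta. We set no bracket for zeta, since the runs show nothing of temperature.

    D + G → J (k = 0.0160 M⁻¹ s⁻¹, Ea = 53.0 kJ mol⁻¹)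
    D → Z (k = 5.90 × 10⁻⁵ s⁻¹, Ea = 124 kJ mol⁻¹)
    E ⇌ G, rate k3*(csat - [G]) (kL = 0.0360 s⁻¹)
    2 D → X (k = 0.00170 M⁻¹ s⁻¹, Ea = 80.0 kJ mol⁻¹)
    (constants at 100 °C)

Alpha gave J 17.6% and Z 27.6%, inside our bracket and inside the forecast's range. Zeta gave J 13.6% and Z 52.1%, so the forecast's 21% stands 7.4 percentage points high. Alpha held D at 36.7% after 1.50 h and 17.7% after 3.00 h, so the clock, itself a reading with its scatter, gives J a rough gain of 4.90% of the charge over that stretch, and alpha gained 5.3 points.

Read alpha earlier, at 50 min, and the same reckoning gives a ceiling of 9.52% and a floor of 7.44%. The computed J there is 8.26%.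

(The readings were computed on assumed constants, noise included.)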